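Take the north and south runs first and read a second-order rate from each; the two people disputing these four flasks both start from it.

| flask | starting material | partner | temperature | remark | time |
|---|---|---|---|---|---|
| north | 0.20 M | 0.80 M | 65 °C | run made earlier |  |
| south-east | 0.80 M | 0.80 M | 100 °C | run made earlier |  |
| south | 0.40 M | 0.40 M | 65 °C | run made earlier |  |
| dawn | 0.40 M | 0.800 M | 130 °C |  | 4.0 h |
| spring | 0.40 M | 0.800 M | 90 °C |  | 4.0 h |
| winter | 0.40 M | 0.800 M | 70 °C |  | 4.0 h |
| dusk | 0.40 M | 0.800 M | 110 °C |  | 4.0 h |

| run | time / h | target / % | starting material / % |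
|---|---|---|---|
| north | 8.00 | 50.3 | 26.5 |
| north | 25.0 | 65.5 | 8.8 |
| north | 50.0 | 67.2 | 6.7 |
| north | 72.0 | 65.6 | 4.7 |
| north | 96.0 | 62.0 | 4.6 |
| south-east | 1.33 | 45.6 | 21.7 |
| south-east | 3.00 | 36.3 | 18.0 |
| south-east | 4.00 | 32.5 | 17.8 |
| south-east | 8.00 | 23.8 | 15.0 |
| south-east | 20.0 | 17.9 | 12.5 |
| south | 8.00 | 28.9 | 58.1 |
| south | 15.0 | 36.3 | 46.2 |
| south | 25.0 | 41.3 | 38.6 |
| south | 50.0 | 43.2 | 33.4 |
| south | 96.0 | 38.1 | 29.3 |

(scatter of a reading: 0.3 percentage points)

- a reading or a percentage of target counts all its forms, free or not
- a reading of starting material is of its free form alone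

1. the best flask by amount of target, in percent of the starting material charged; "all alike" if 1.5 percentage points covers them all (dawn / spring / winter / dusk / all alike)
2. amount of target at the end, in percent of the starting material charged, dawn
3. amount of target at the end, in percent of the starting material charged, spring
4. amount of target at the end, in percent of the starting material charged, winter
5. amount of target at the end, in percent of the starting material charged, dusk

Integrating the rate k[starting material][partner] in closed form, with the brackets read at the charge, leaves after time t an unused share f = ([partner] − [starting material]) / ([partner]·exp(([partner] − [starting material])kt) − [starting material]). For equal charges it becomes f = 1/(1 + [starting material]kt). My reckoning gives k = 0.225 M⁻¹ h⁻¹ from the south run and 0.234 M⁻¹ h⁻¹ from the north run, with different charges at the same temperature. The first south-east reading gives 3.39 M⁻¹ h⁻¹ at 100 °C. Interpolating ln k linearly in temperature gives spring 1.58 M⁻¹ h⁻¹, so f = 4.15%, and winter 0.343 M⁻¹ h⁻¹, so f = 40.6%. At the first north reading, 68.4% of the used starting material stood as target, and I take this reading as the selectivity. Multiplying it by 1 − f gives 65.6% for spring, the made share, meaning my estimate of the target a flask has made by its end before any fading, in percent of the starting material charged.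

The finisher holds that heat merely completes the making, so target follows the made share: winter 40.7%, spring 65.6%, dusk 68.4%, and he picks the hot flasks. The fader answers that made target shrinks. In the south-east run the readings fell at 0.127 h⁻¹ in first-order terms, and late in the north run at 0.00175 h⁻¹. Interpolated, that is 0.0373 h⁻¹ for spring, which my reckoning turns into 56.5% there, and extrapolated for dusk it is 0.431 h⁻¹, far faster than spring's.

The forecast takes the fader's side with a lower spring number than mine, saying that spring “completes, then loses modestly”: best spring, with dawn 21%, spring 52%, winter 40%, dusk 36%.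

The flasks give dawn 36.7%, spring 55.0%, winter 43.0% and dusk 30.9%, so spring is best and the fader wins the choice, though dawn stands above dusk where the forecast had it below. The finisher keeps the stretch from winter to spring, where target stood higher in the hotter flask.

    partner → decomposition product (k = 6.05 × 10⁻⁴ h⁻¹, Ea = 130 kJ mol⁻¹)
    target ⇌ isomer of the product B (K = 17.4, k = 0.0140 h⁻¹, Ea = 107 kJ mol⁻¹, ΔH = −53.0 kJ mol⁻¹)
    starting material + partner ⇌ target (K = 18.0 M⁻¹, k = 0.303 M⁻¹ h⁻¹, Ea = 96.0 kJ mol⁻¹, ΔH = 12.0 kJ mol⁻¹)
    starting material + partner ⇌ isomer of the product A (K = 2.80 M⁻¹, k = 0.144 M⁻¹ h⁻¹, Ea = 89.0 kJ mol⁻¹, ΔH = 23.0 kJ mol⁻¹)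
    partner + target ⇌ idle adduct, settled at all times (K = 1.40 M⁻¹, ΔH = −28.0 kJ mol⁻¹)
    (constants at 70 °C)

Spring's made share of 65.6% stands against 55.0% of target, all its forms counted, plus 16.4% of isomer of the product B, together 71.4%, with 8.13% of starting material left against f = 4.15%. The neighbouring flask is spring with 0.68 M of starting material, 1.18 equiv of partner. The same k gives f = 11.7% and a made share of 60.4%. That neighbouring flask ends with 17% of its starting material still there, unbound, and 48.3% of target, all its forms counted, plus 16.1% of isomer of the product B, together 64.4%.

The earlier runs and the new flask are simulated on assumed constants.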